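## Retrosynthetic overview

- The strategy rests on the benzene ring: C7a, which must carry the lactone carbonyl C1, lies between C7 (OMe) and C3a (bearing the C3 carbinol). These two 1,3-related groups jointly direct a lithium base to C7a. The five-membered lactone ring (C1, O2, C3, C3a, C7a) is the only ring made and is closed last: C7a–C1 by capture of CO2, C1–O2 by acyl substitution, on an (S)-benzylic alcohol whose O5 is a bulky triisopropylsilyl ether.
- C3 is set by Corey–Bakshi–Shibata reduction of an aryl ketone, made by Grignard addition of the side chain to the silylated aldehyde (C3–C1′) and oxidation.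
- The side chain is built at C9′–C10′ by Weinreb ketone synthesis from (S)-γ-valerolactone (source of C13′) and non-8-enylmagnesium bromide. The C10′ ketone is masked as a dioxolane, O13′ as a silyl ether, and the terminal alkene is turned into the primary bromide.
- End game: fluoride frees the phenol; aqueous acid removes the dioxolane and the alkyl silyl ether.

Key step: step 11

Assumption: 9-bromonon-1-ene is taken as commercially available, its alkene serving as a masked primary bromide. Phthalide numbering (C1 carbonyl, O2, C3, C3a, C4–C7, C7a) and side-chain numbering C1′–C14′ are used; both stereocentres of the target are (S).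

## Route

Step 1
Reactants: 1 (S)-γ-valerolactone
Product: 2 (4S)-4-hydroxy-N-methoxy-N-methylpentanamide
Conditions: MeNH(OMe)·HCl (1.5 equiv), i-PrMgCl (3.0 equiv), THF, −20 → 0 °C; aq. NH4Cl; crude used at once
Reagents that add atoms: N,O-dimethylhydroxylamine hydrochloride, CNOC.Cl
Why: Aminolysis of the lactone by the magnesium amide of N,O-dimethylhydroxylamine (Weinreb amide formation) cleaves only the acyl–oxygen bond, so the C13′ stereocentre bought with 1 is untouched.

Step 2
Reactants: 2 (4S)-4-hydroxy-N-methoxy-N-methylpentanamide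
Product: 3 (4S)-4-(tert-butyldimethylsilyloxy)-N-methoxy-N-methylpentanamide
Conditions: TBSCl (1.3 equiv), imidazole (2.5 equiv), DMF, rt
Reagents that add atoms: tert-butyldimethylsilyl chloride, CC(C)(C)[Si](C)(C)Cl
Why: Imidazole-promoted silylation of the secondary alcohol traps the open-chain amide and stops relactonisation.

Step 3
Reactants: 4 9-bromonon-1-ene; 3 (4S)-4-(tert-butyldimethylsilyloxy)-N-methoxy-N-methylpentanamide
Product: 6 (2S)-2-(tert-butyldimethylsilyloxy)tetradec-13-en-5-one, via non-8-enylmagnesium bromide 5 (not isolated)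
Conditions: 4, Mg, THF, rt → 40 °C; then 3, THF, 0 °C; aq. NH4Cl
Reagents that add atoms: none
Why: Weinreb ketone synthesis forms the C9′–C10′ bond; the chelated magnesium adduct collapses to the ketone only on work-up, so no second addition occurs.

Step 4
Reactants: 6 (2S)-2-(tert-butyldimethylsilyloxy)tetradec-13-en-5-one
Product: 7 2-[(3S)-3-(tert-butyldimethylsilyloxy)butyl]-2-(non-8-enyl)-1,3-dioxolane
Conditions: TMSOCH2CH2OTMS (2 equiv), TMSOTf (5 mol%), CH2Cl2, −78 → −20 °C; pyridine quench
Reagents that add atoms: 1,2-bis(trimethylsilyloxy)ethane, C[Si](C)(C)OCCO[Si](C)(C)C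
Why: TMSOTf-catalysed ketalisation with the bis-silyl ether of ethylene glycol is driven by formation of hexamethyldisiloxane and, being aprotic and cold, should leave the secondary silyl ether in place.

Step 5
Reactants: 7 2-[(3S)-3-(tert-butyldimethylsilyloxy)butyl]-2-(non-8-enyl)-1,3-dioxolane
Product: 9 9-{2-[(3S)-3-(tert-butyldimethylsilyloxy)butyl]-1,3-dioxolan-2-yl}nonan-1-ol, via B-alkyl-9-BBN adduct 8 (not isolated)
Conditions: 9-BBN (1.3 equiv), THF, 0 °C → rt; then 3 M NaOH, 30% H2O2, 0 °C → rt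
Reagents that add atoms: hydrogen peroxide, OO
Why: Anti-Markovnikov hydroboration of the terminal alkene and oxidation of the C–B bond give the primary alcohol; the ketal and silyl ether are inert to both stages.

Step 6
Reactants: 9 9-{2-[(3S)-3-(tert-butyldimethylsilyloxy)butyl]-1,3-dioxolan-2-yl}nonan-1-ol
Product: 10 2-(9-bromononyl)-2-[(3S)-3-(tert-butyldimethylsilyloxy)butyl]-1,3-dioxolane
Conditions: CBr4, PPh3, 2,6-lutidine (0.1 equiv), CH2Cl2, 0 °C
Reagents that add atoms: carbon tetrabromide, BrC(Br)(Br)Br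
Why: The Appel reaction converts the primary alcohol into the bromide under near-neutral conditions that the dioxolane tolerates.

Step 7
Reactants: 11 3-hydroxy-5-methoxybenzaldehyde
Product: 12 3-methoxy-5-(triisopropylsilyloxy)benzaldehyde
Conditions: TIPSCl (1.2 equiv), imidazole (2.5 equiv), DMF, rt
Reagents that add atoms: triisopropylsilyl chloride, CC(C)[Si](Cl)(C(C)C)C(C)C
Why: Imidazole-promoted silylation of the phenol installs an ether that is stable to organomagnesium and organolithium reagents and later shields C4 and C6.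

Step 8
Reactants: 10 2-(9-bromononyl)-2-[(3S)-3-(tert-butyldimethylsilyloxy)butyl]-1,3-dioxolane; 12 3-methoxy-5-(triisopropylsilyloxy)benzaldehyde
Product: 14 (1RS)-10-{2-[(3S)-3-(tert-butyldimethylsilyloxy)butyl]-1,3-dioxolan-2-yl}-1-[3-methoxy-5-(triisopropylsilyloxy)phenyl]decan-1-ol (both C3 epimers), via alkylmagnesium bromide 13 (not isolated)
Conditions: 10, Mg (activated with 1,2-dibromoethane), THF, 40 °C; then 12, THF, −20 → 0 °C; aq. NH4Cl
Reagents that add atoms: none
Why: Grignard addition to the non-enolisable aromatic aldehyde forms the C3–C1′ bond; C3 is formed without control, which does not matter because it is made planar again in step 9.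

Step 9
Reactants: 14 (1RS)-10-{2-[(3S)-3-(tert-butyldimethylsilyloxy)butyl]-1,3-dioxolan-2-yl}-1-[3-methoxy-5-(triisopropylsilyloxy)phenyl]decan-1-ol
Product: 15 10-{2-[(3S)-3-(tert-butyldimethylsilyloxy)butyl]-1,3-dioxolan-2-yl}-1-[3-methoxy-5-(triisopropylsilyloxy)phenyl]decan-1-one
Conditions: Dess–Martin periodinane (1.3 equiv), NaHCO3, CH2Cl2, rt
Reagents that add atoms: none
Why: Dess–Martin oxidation of the benzylic alcohol under buffered conditions gives the aryl ketone and spares the dioxolane and both silyl ethers.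

Step 10
Reactants: 15 10-{2-[(3S)-3-(tert-butyldimethylsilyloxy)butyl]-1,3-dioxolan-2-yl}-1-[3-methoxy-5-(triisopropylsilyloxy)phenyl]decan-1-one
Product: 16 (1S)-10-{2-[(3S)-3-(tert-butyldimethylsilyloxy)butyl]-1,3-dioxolan-2-yl}-1-[3-methoxy-5-(triisopropylsilyloxy)phenyl]decan-1-ol
Conditions: (R)-2-methyl-CBS-oxazaborolidine (0.15 equiv), BH3·SMe2 (0.7 equiv), THF, −20 °C; MeOH quench
Reagents that add atoms: none
Why: Corey–Bakshi–Shibata reduction: the (R)-oxazaborolidine–borane complex binds the ketone with the aryl group as the large substituent and delivers hydride to the Re face, which sets C3 as (S).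

Step 11
Reactants: 16 (1S)-10-{2-[(3S)-3-(tert-butyldimethylsilyloxy)butyl]-1,3-dioxolan-2-yl}-1-[3-methoxy-5-(triisopropylsilyloxy)phenyl]decan-1-ol
Product: 19 (3S)-3-(9-{2-[(3S)-3-(tert-butyldimethylsilyloxy)butyl]-1,3-dioxolan-2-yl}nonyl)-7-methoxy-5-(triisopropylsilyloxy)isobenzofuran-1(3H)-one, via C7a-lithiated lithium alkoxide 17 (not isolated), via hydroxy acid 18 (not isolated)
Conditions: n-BuLi (2.5 equiv), TMEDA (2.5 equiv), Et2O–hexane, 0 °C → rt; CO2 (g), −78 °C → rt; 10% aq. citric acid, 0 °C; PPTS (cat.), CH2Cl2, rt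
Reagents that add atoms: carbon dioxide, O=C=O
Why: The first equivalent of n-BuLi forms the lithium alkoxide of 16; this alkoxide and the methoxy oxygen hold the second n-BuLi/TMEDA unit over the one ring carbon between them, so deprotonation gives aryllithium 17, which adds to CO2. The closest known reaction type is the alkoxide- and methoxy-directed ortho-lithiation and carboxylation of 3-methoxybenzyl alcohols to 7-methoxyphthalides. On mild acidification hydroxy acid 18 closes the five-membered lactone ring by 5-exo-trig attack of the C3 oxygen on the carboxyl carbon (C1–O2 bond) with loss of water. No stereocentre is created: C3 is an alkoxide carbon during the metalation, is not deprotonated and no bond to it is broken, so the (S) configuration from step 10 is carried over. The selectivity needed is for C7a over C4 and C6; it is secured by the 1,3-relationship of the two directing groups and by the bulky, poorly coordinating triisopropylsilyl ether on O5, which shields both of its neighbours. The dioxolane and the alkyl silyl ether offer n-BuLi no acidic or electrophilic site, and the buffered acid quench should leave them on.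

Step 12
Reactants: 19 (3S)-3-(9-{2-[(3S)-3-(tert-butyldimethylsilyloxy)butyl]-1,3-dioxolan-2-yl}nonyl)-7-methoxy-5-(triisopropylsilyloxy)isobenzofuran-1(3H)-one
Product: 20 (3S)-3-(9-{2-[(3S)-3-(tert-butyldimethylsilyloxy)butyl]-1,3-dioxolan-2-yl}nonyl)-5-hydroxy-7-methoxyisobenzofuran-1(3H)-one
Conditions: Bu4NF (1.2 equiv), AcOH (1.2 equiv), THF, 0 °C → rt
Reagents that add atoms: none
Why: Fluoride cleaves the aryl silyl ether far faster than the secondary alkyl silyl ether because phenoxide is the better leaving group; the acetic acid buffer protects the lactone and the C3–H.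

Step 13
Reactants: 20 (3S)-3-(9-{2-[(3S)-3-(tert-butyldimethylsilyloxy)butyl]-1,3-dioxolan-2-yl}nonyl)-5-hydroxy-7-methoxyisobenzofuran-1(3H)-one
Product: 21 (3S)-5-hydroxy-3-[(13S)-13-hydroxy-10-oxotetradecyl]-7-methoxyisobenzofuran-1(3H)-one (target)
Conditions: 2 M aq. HCl–THF (1:3), rt
Reagents that add atoms: water, O
Why: Acid-catalysed hydrolysis removes the dioxolane and the secondary silyl ether together; no alcohol co-solvent is used, so the freed γ-hydroxy ketone is not trapped as a mixed ketal, and neither stereocentre is touched.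

## Compound list

1 | (S)-γ-valerolactone [(5S)-5-methyloxolan-2-one] | O=C1CC[C@H](C)O1 | starting material
2 | (4S)-4-hydroxy-N-methoxy-N-methylpentanamide | CON(C)C(=O)CC[C@H](C)O | intermediate
3 | (4S)-4-(tert-butyldimethylsilyloxy)-N-methoxy-N-methylpentanamide | CON(C)C(=O)CC[C@H](C)O[Si](C)(C)C(C)(C)C | intermediate
4 | 9-bromonon-1-ene | C=CCCCCCCCBr | starting material
5 | non-8-enylmagnesium bromide | C=CCCCCCCC[Mg]Br | intermediate
6 | (2S)-2-(tert-butyldimethylsilyloxy)tetradec-13-en-5-one | C=CCCCCCCCC(=O)CC[C@H](C)O[Si](C)(C)C(C)(C)C | intermediate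
7 | 2-[(3S)-3-(tert-butyldimethylsilyloxy)butyl]-2-(non-8-enyl)-1,3-dioxolane | C=CCCCCCCCC1(OCCO1)CC[C@H](C)O[Si](C)(C)C(C)(C)C | intermediate
8 | 9-(9-{2-[(3S)-3-(tert-butyldimethylsilyloxy)butyl]-1,3-dioxolan-2-yl}nonyl)-9-borabicyclo[3.3.1]nonane | B1(CCCCCCCCCC3(OCCO3)CC[C@H](C)O[Si](C)(C)C(C)(C)C)C2CCCC1CCC2 | intermediate
9 | 9-{2-[(3S)-3-(tert-butyldimethylsilyloxy)butyl]-1,3-dioxolan-2-yl}nonan-1-ol | OCCCCCCCCCC1(OCCO1)CC[C@H](C)O[Si](C)(C)C(C)(C)C | intermediate
10 | 2-(9-bromononyl)-2-[(3S)-3-(tert-butyldimethylsilyloxy)butyl]-1,3-dioxolane | BrCCCCCCCCCC1(OCCO1)CC[C@H](C)O[Si](C)(C)C(C)(C)C | intermediate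
11 | 3-hydroxy-5-methoxybenzaldehyde | COc1cc(O)cc(C=O)c1 | starting material
12 | 3-methoxy-5-(triisopropylsilyloxy)benzaldehyde | COc1cc(O[Si](C(C)C)(C(C)C)C(C)C)cc(C=O)c1 | intermediate
13 | (9-{2-[(3S)-3-(tert-butyldimethylsilyloxy)butyl]-1,3-dioxolan-2-yl}nonyl)magnesium bromide | Br[Mg]CCCCCCCCCC1(OCCO1)CC[C@H](C)O[Si](C)(C)C(C)(C)C | intermediate
14 | (1RS)-10-{2-[(3S)-3-(tert-butyldimethylsilyloxy)butyl]-1,3-dioxolan-2-yl}-1-[3-methoxy-5-(triisopropylsilyloxy)phenyl]decan-1-ol (both C3 epimers) | COc1cc(O[Si](C(C)C)(C(C)C)C(C)C)cc(c1)C(O)CCCCCCCCCC1(OCCO1)CC[C@H](C)O[Si](C)(C)C(C)(C)C | intermediate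
15 | 10-{2-[(3S)-3-(tert-butyldimethylsilyloxy)butyl]-1,3-dioxolan-2-yl}-1-[3-methoxy-5-(triisopropylsilyloxy)phenyl]decan-1-one | COc1cc(O[Si](C(C)C)(C(C)C)C(C)C)cc(c1)C(=O)CCCCCCCCCC1(OCCO1)CC[C@H](C)O[Si](C)(C)C(C)(C)C | intermediate
16 | (1S)-10-{2-[(3S)-3-(tert-butyldimethylsilyloxy)butyl]-1,3-dioxolan-2-yl}-1-[3-methoxy-5-(triisopropylsilyloxy)phenyl]decan-1-ol | COc1cc(O[Si](C(C)C)(C(C)C)C(C)C)cc(c1)[C@@H](O)CCCCCCCCCC1(OCCO1)CC[C@H](C)O[Si](C)(C)C(C)(C)C | intermediate
17 | lithium (1S)-alkoxide of 16 lithiated at the ring carbon between the methoxy and carbinol groups (C7a) | COc1cc(O[Si](C(C)C)(C(C)C)C(C)C)cc(c1[Li])[C@@H](O[Li])CCCCCCCCCC1(OCCO1)CC[C@H](C)O[Si](C)(C)C(C)(C)C | intermediate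
18 | 2-[(1S)-10-{2-[(3S)-3-(tert-butyldimethylsilyloxy)butyl]-1,3-dioxolan-2-yl}-1-hydroxydecyl]-6-methoxy-4-(triisopropylsilyloxy)benzoic acid | COc1cc(O[Si](C(C)C)(C(C)C)C(C)C)cc(c1C(=O)O)[C@@H](O)CCCCCCCCCC1(OCCO1)CC[C@H](C)O[Si](C)(C)C(C)(C)C | intermediate
19 | (3S)-3-(9-{2-[(3S)-3-(tert-butyldimethylsilyloxy)butyl]-1,3-dioxolan-2-yl}nonyl)-7-methoxy-5-(triisopropylsilyloxy)isobenzofuran-1(3H)-one | COc1cc(O[Si](C(C)C)(C(C)C)C(C)C)cc2c1C(=O)O[C@H]2CCCCCCCCCC1(OCCO1)CC[C@H](C)O[Si](C)(C)C(C)(C)C | intermediate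
20 | (3S)-3-(9-{2-[(3S)-3-(tert-butyldimethylsilyloxy)butyl]-1,3-dioxolan-2-yl}nonyl)-5-hydroxy-7-methoxyisobenzofuran-1(3H)-one | COc1cc(O)cc2c1C(=O)O[C@H]2CCCCCCCCCC1(OCCO1)CC[C@H](C)O[Si](C)(C)C(C)(C)C | intermediate
21 | (3S)-5-hydroxy-3-[(13S)-13-hydroxy-10-oxotetradecyl]-7-methoxyisobenzofuran-1(3H)-one | COc1cc(O)cc2c1C(=O)O[C@H]2CCCCCCCCCC(=O)CC[C@H](C)O | target

## Step count and risks

Total step count: 13. Longest linear sequence: 12 steps (steps 1–6 and 8–13, from (S)-γ-valerolactone); step 7 is the one-step aryl arm.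

The three steps most likely to fail:

**Step 11.** The second deprotonation of the hindered secondary lithium alkoxide may stall or stray: slow metalation in the aggregated dianion, or competing attack beside the silyl ether or at silicon-bound methyl groups. The carboxyl group would then not be placed cleanly at C7a. The fallback fixes the metal-bearing carbon with a bromine atom put on the simple aldehyde and exchanges it for lithium at the end. It sets out from aldehyde 12. In situ protection as the lithium α-amino alkoxide with lithium N,N,N′-trimethylethylenediamide, ortho-lithiation with n-BuLi (THF, −20 °C) between the masked formyl group and the methoxy group, and quench with 1,2-dibromo-1,1,2,2-tetrachloroethane should give, after aqueous work-up, 2-bromo-3-methoxy-5-(triisopropylsilyloxy)benzaldehyde F1. Addition of Grignard reagent 13 as in step 8 should give the 2-bromoaryl carbinol F2; Dess–Martin oxidation the 2-bromoaryl ketone F3; and Corey–Bakshi–Shibata reduction with the (R)-catalyst the (S)-2-bromoaryl carbinol F4. Treatment of F4 with n-BuLi (2.2 equiv, THF, −78 °C) removes the hydroxyl proton and exchanges bromine for lithium. This gives dilithio compound 17 with the metal at the defined carbon, where the route is rejoined; 17 is carboxylated and lactonised to 19 as in step 11.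

**Step 10.** The hydride transfer may discriminate poorly between the aryl group and the long n-alkyl chain. The C3 epimer so formed could not be separated later, since C13′ is remote. The fallback sets C3 in a carbon–carbon bond-forming step instead. It sets out from bromide 10 and aldehyde 12. NaI in acetone (Finkelstein exchange) should give 2-[(3S)-3-(tert-butyldimethylsilyloxy)butyl]-2-(9-iodononyl)-1,3-dioxolane F7. Iodine–zinc exchange with Et2Zn (CuI cat., neat, 50 °C, volatiles removed) should give bis(9-{2-[(3S)-3-(tert-butyldimethylsilyloxy)butyl]-1,3-dioxolan-2-yl}nonyl)zinc F8. Addition of F8 to 12 with Ti(OiPr)4 and catalytic (1R,2R)-1,2-bis(trifluoromethanesulfonamido)cyclohexane in toluene at −20 °C should transfer the alkyl group to the Si face of the aldehyde. This gives (S)-alcohol 16 directly, where the route is rejoined; 14 and 15 are bypassed.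

**Step 8.** Magnesium insertion into the long-chain bromide 10 may be accompanied by Wurtz-type homocoupling or protonation of the organometallic, so that the valuable chain is lost before it meets the aldehyde. The fallback reverses the polarity (Corey–Seebach alkylation), so that 10 serves as the electrophile. It sets out from aldehyde 12 and bromide 10. Aldehyde 12 with propane-1,3-dithiol and BF3·OEt2 (cat.) in CH2Cl2 should give 2-[3-methoxy-5-(triisopropylsilyloxy)phenyl]-1,3-dithiane F5. Deprotonation with n-BuLi (THF, −78 → −20 °C) and alkylation with 10 should give the 2-aryl-2-alkyl-1,3-dithiane F6. Removal of the dithiane with MeI and CaCO3 in aqueous MeCN should give ketone 15, where the route is rejoined; 14 and step 9 are bypassed.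

## Further compounds

F1 | step 11 | 2-bromo-3-methoxy-5-(triisopropylsilyloxy)benzaldehyde | COc1cc(O[Si](C(C)C)(C(C)C)C(C)C)cc(C=O)c1Br
F2 | step 11 | (1RS)-1-[2-bromo-3-methoxy-5-(triisopropylsilyloxy)phenyl]-10-{2-[(3S)-3-(tert-butyldimethylsilyloxy)butyl]-1,3-dioxolan-2-yl}decan-1-ol | COc1cc(O[Si](C(C)C)(C(C)C)C(C)C)cc(c1Br)C(O)CCCCCCCCCC1(OCCO1)CC[C@H](C)O[Si](C)(C)C(C)(C)C
F3 | step 11 | 1-[2-bromo-3-methoxy-5-(triisopropylsilyloxy)phenyl]-10-{2-[(3S)-3-(tert-butyldimethylsilyloxy)butyl]-1,3-dioxolan-2-yl}decan-1-one | COc1cc(O[Si](C(C)C)(C(C)C)C(C)C)cc(c1Br)C(=O)CCCCCCCCCC1(OCCO1)CC[C@H](C)O[Si](C)(C)C(C)(C)C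
F4 | step 11 | (1S)-1-[2-bromo-3-methoxy-5-(triisopropylsilyloxy)phenyl]-10-{2-[(3S)-3-(tert-butyldimethylsilyloxy)butyl]-1,3-dioxolan-2-yl}decan-1-ol | COc1cc(O[Si](C(C)C)(C(C)C)C(C)C)cc(c1Br)[C@@H](O)CCCCCCCCCC1(OCCO1)CC[C@H](C)O[Si](C)(C)C(C)(C)C
F5 | step 8 | 2-[3-methoxy-5-(triisopropylsilyloxy)phenyl]-1,3-dithiane | COc1cc(O[Si](C(C)C)(C(C)C)C(C)C)cc(c1)C1SCCCS1
F6 | step 8 | 2-(9-{2-[(3S)-3-(tert-butyldimethylsilyloxy)butyl]-1,3-dioxolan-2-yl}nonyl)-2-[3-methoxy-5-(triisopropylsilyloxy)phenyl]-1,3-dithiane | COc1cc(O[Si](C(C)C)(C(C)C)C(C)C)cc(c1)C1(SCCCS1)CCCCCCCCCC1(OCCO1)CC[C@H](C)O[Si](C)(C)C(C)(C)C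
F7 | step 10 | 2-[(3S)-3-(tert-butyldimethylsilyloxy)butyl]-2-(9-iodononyl)-1,3-dioxolane | ICCCCCCCCCC1(OCCO1)CC[C@H](C)O[Si](C)(C)C(C)(C)C
F8 | step 10 | bis(9-{2-[(3S)-3-(tert-butyldimethylsilyloxy)butyl]-1,3-dioxolan-2-yl}nonyl)zinc | CC(C)(C)[Si](C)(C)O[C@@H](C)CCC1(OCCO1)CCCCCCCCC[Zn]CCCCCCCCCC1(OCCO1)CC[C@H](C)O[Si](C)(C)C(C)(C)C
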